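**Strategy.** The trans-fused α-methylene-γ-butyrolactone of the hydroxylated half (ring C: O–C8–C7–C11–C12, xanthane numbering) is disconnected into CO2, a C11 alkenyl bromide and a cis C8 mesylate. The key step, a nickel-catalysed reductive carboxylation with SN2 lactonisation in the same flask, forms C11–C12 and O–C8 at once and inverts C8. It exploits that the two halves differ in configuration only at C8: one trans bromo alcohol gives the cis lactone of the spiro half after mesylation with retention and ring C after mesylation with inversion, each time through the same CO2 annulation. The precursor is a Diels–Alder/ene-derived dimer whose diene half still carries bromide and mesylate.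

Key step: step 11

Numbering: xanthane numbering throughout; C1–C15 for the hydroxylated half (fragment 1), primed numbers for the spiro-lactone half (fragment 2). Ring A is the cycloheptane C1/C5–C10, ring B the cyclohexene C1–C2–C3–C11'–C13'–C5, ring C the lactone named above.

Assumption: the ligand antipodes named in steps 1 and 4 are taken to be those that give the configurations drawn; if the sense of induction is the opposite, the mirror-image ligand is used.

**Step 1**
Reactants: 1 (E)-but-2-enal (crotonaldehyde); 2 (triisopropylsilyl)acetylene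
Product: 3 (S)-3-methyl-5-(triisopropylsilyl)pent-4-ynal
Conditions: [Rh(OAc)(C2H4)2]2 (2.5 mol%), (R)-DTBM-SEGPHOS (6 mol%), MeOH, 40 °C
Reagents that add atoms: none
Why: Rhodium-catalysed asymmetric conjugate alkynylation of an enal, in which the bulky silyl alkyne suppresses alkyne dimerisation and the chiral bisphosphine selects the enal face to set the future C10 as S.

**Step 2**
Reactants: 4 prop-2-yn-1-ol (propargyl alcohol); 5 3-bromoprop-1-ene (allyl bromide)
Product: 6 (Z)-2-bromohexa-2,5-dien-1-ol
Conditions: PdBr2(PhCN)2 (3 mol%), allyl bromide (10 equiv, as solvent), 20 °C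
Reagents that add atoms: none
Why: Palladium-catalysed bromoallylation of a terminal alkyne: cis-bromopalladation places Br on the internal carbon, allyl bromide inserts and β-bromide elimination returns the catalyst, giving the Z alkene (Br cis to allyl).

**Step 3**
Reactants: 6 (Z)-2-bromohexa-2,5-dien-1-ol
Product: 7 (Z)-1,2-dibromohexa-2,5-diene
Conditions: CBr4, PPh3, CH2Cl2, 0 °C
Reagents that add atoms: tetrabromomethane BrC(Br)(Br)Br
Why: Appel bromination of the primary allylic alcohol by SN2 at the unhindered carbon, leaving the alkenyl bromide and the alkene geometry untouched.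

**Step 4**
Reactants: 3 (S)-3-methyl-5-(triisopropylsilyl)pent-4-ynal; 7 (Z)-1,2-dibromohexa-2,5-diene
Product: 9 (3R,4R,6S)-2-bromo-6-methyl-3-(prop-2-en-1-yl)oct-1-en-7-yn-4-ol, via trimethylsilyl ether 8 (not isolated)
Conditions: CrCl2 (10 mol%), (S,S)-1,8-bis(4-isopropyl-4,5-dihydrooxazol-2-yl)-3,6-diphenyl-9H-carbazole (10 mol%), Mn powder, Me3SiCl, i-Pr2NEt, THF, 20 °C; then Bu4NF (2.5 equiv), THF, 0 °C
Reagents that add atoms: none
Why: Catalytic asymmetric Nozaki–Hiyama–Kishi 2-bromoallylation, in which divalent chromium (regenerated by manganese) inserts only into the allylic C–Br bond and the γ-substituted allylchromium adds through a chair transition state with the allyl substituent equatorial to give the anti adduct whatever the alkene geometry (hydroxyl anti to the allyl group along the chain C9–C8–C7–C11, which places OH and bromovinyl trans on the later ring), the ligand directing attack to the Si face of the aldehyde (C8 R, C7 R), after which fluoride removes both silyl groups.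

**Step 5**
Reactants: 9 (3R,4R,6S)-2-bromo-6-methyl-3-(prop-2-en-1-yl)oct-1-en-7-yn-4-ol; 10 but-3-en-2-one (methyl vinyl ketone)
Product: 11 (E)-4-[(4R,5R,7S)-4-(1-bromoethenyl)-5-hydroxy-7-methylcyclohept-1-en-1-yl]but-3-en-2-one
Conditions: second-generation Hoveyda–Grubbs catalyst (10 mol%), methyl vinyl ketone (10 equiv), CH2Cl2, 40 °C
Reagents that add atoms: none
Why: Domino enyne ring-closing metathesis/cross-metathesis, in which the ruthenium alkylidene formed at the allyl terminus closes onto the alkyne in the exo mode to give the cycloheptene and the resulting vinyl carbene is captured by the enone as the E dienone, the free hydroxyl being tolerated and the 1,1-disubstituted bromoalkene being inert.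

**Step 6**
Reactants: 11 (E)-4-[(4R,5R,7S)-4-(1-bromoethenyl)-5-hydroxy-7-methylcyclohept-1-en-1-yl]but-3-en-2-one
Product: 12 (1R,2R,6S)-2-(1-bromoethenyl)-6-methyl-5-[(E)-3-oxobut-1-en-1-yl]cyclohept-4-en-1-yl methanesulfonate
Conditions: MsCl, Et3N, CH2Cl2, −10 °C
Reagents that add atoms: methanesulfonyl chloride CS(=O)(=O)Cl
Why: Sulfonylation at oxygen turns C8–O into a leaving group with retention, so the mesylate stays trans to the C7 bromovinyl group.

**Step 7**
Reactants: 12 (1R,2R,6S)-2-(1-bromoethenyl)-6-methyl-5-[(E)-3-oxobut-1-en-1-yl]cyclohept-4-en-1-yl methanesulfonate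
Product: 14 (3aS,7S,8aS)-7-methyl-3-methylidene-6-[(E)-3-oxobut-1-en-1-yl]-4,7,8,8a-tetrahydro-3aH-cyclohepta[b]furan-2-one, via manganese carboxylate 13 (not isolated)
Conditions: NiBr2(2,2'-bipyridine) (10 mol%), Mn powder (3 equiv), CO2 (1 atm), DMA, 25 °C; then 50 °C
Reagents that add atoms: carbon dioxide O=C=O
Why: Nickel-catalysed reductive carboxylation of the alkenyl bromide with CO2 followed by SN2 lactonisation: zerovalent nickel (regenerated by manganese) inserts into C11–Br, the alkenylnickel takes up CO2, and the manganese carboxylate 13 displaces the trans mesylate from the back (5-exo-tet), which inverts C8 and gives the cis-fused α-methylene lactone under anhydrous, base-free conditions.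

**Step 8**
Reactants: 11 (E)-4-[(4R,5R,7S)-4-(1-bromoethenyl)-5-hydroxy-7-methylcyclohept-1-en-1-yl]but-3-en-2-one
Product: 15 (1S,2R,6S)-2-(1-bromoethenyl)-6-methyl-5-[(E)-3-oxobut-1-en-1-yl]cyclohept-4-en-1-yl methanesulfonate
Conditions: MsOH (1.3 equiv), Et3N (0.4 equiv), PPh3, DIAD, toluene, 0 to 60 °C
Reagents that add atoms: methanesulfonic acid CS(=O)(=O)O
Why: Mitsunobu sulfonylation, in which the alkoxyphosphonium ion formed from 11, PPh3 and DIAD is displaced by methanesulfonate (kept in solution as its triethylammonium salt) in an SN2 reaction that inverts C8 (R to S) and gives the cis mesylate under nearly neutral conditions that spare the dienone and the alkenyl bromide.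

**Step 9**
Reactants: 15 (1S,2R,6S)-2-(1-bromoethenyl)-6-methyl-5-[(E)-3-oxobut-1-en-1-yl]cyclohept-4-en-1-yl methanesulfonate; 14 (3aS,7S,8aS)-7-methyl-3-methylidene-6-[(E)-3-oxobut-1-en-1-yl]-4,7,8,8a-tetrahydro-3aH-cyclohepta[b]furan-2-one
Product: 16 Diels–Alder adduct (ring B with C1=C2; 3-acetyl; 7-(1-bromoethenyl); 8-mesyloxy; spiro at C11'; 3S,5S,7R,8S,10S,7'S,8'S,10'S,11'R)
Conditions: toluene (2 M in the diene), BHT (5 mol%), 85 °C, the diene 15 in threefold excess, slow addition of the dienophile 14, unreacted diene recovered
Reagents that add atoms: none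
Why: Thermal Diels–Alder reaction in which the s-cis C5=C1–C2=C3 dienone of 15, which carries no reactive dienophile, adds to the exocyclic C11'=C13' of 14 with the "ortho" orientation imposed by the C3 acetyl group (bonds C3–C11' and C5–C13'), on the convex face of the cis-fused lactone with its carbonyl exo (sets C11'), and on the face of ring A opposite the C7 bromovinyl and C8 mesyloxy groups (sets C5, and C3 with H-3 cis to H-5 from the E alkene).

**Step 10**
Reactants: 16 Diels–Alder adduct
Product: 18 C1 tertiary alcohol with the ring B enone C2=C3 (1R,5S,7R,8S,10S,7'S,8'S,10'S,11'R), via C1 hydroperoxide 17 (not isolated)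
Conditions: O2, tetraphenylporphyrin (1 mol%), visible light, CH2Cl2, 0 °C; then PPh3, 0 °C
Reagents that add atoms: dioxygen O=O
Why: Schenck ene reaction of singlet oxygen at the only electron-rich alkene (C1=C2), in which oxygen adds to C1 on the less hindered face of ring B (that of H-3 and H-5) while abstracting the ketone-activated H-3 from the same face, so the alkene moves into conjugation (C2=C3) and the C1–O bond is cis to H-5 (1R), and triphenylphosphine then reduces the hydroperoxide.

**Step 11**
Reactants: 18 C1 tertiary alcohol with C11 bromide and cis C8 mesylate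
Product: 20 the target CNP0168949.5, via C12 manganese carboxylate 19 (not isolated)
Conditions: NiBr2(2,2'-bipyridine) (10 mol%), Mn powder (3 equiv), CO2 (1 atm), DMA, 25 °C; then 50 °C
Reagents that add atoms: carbon dioxide O=C=O
Why: Zerovalent nickel, regenerated by manganese, inserts into the C11–Br bond, the reduced alkenylnickel captures CO2 at carbon to form C11–C12, and the manganese carboxylate 19 so released displaces the C8 mesylate intramolecularly to form O–C8. The closest known reaction types are the nickel-catalysed reductive carboxylation of alkenyl halides with CO2 and the SN2 lactonisation of γ-sulfonyloxy carboxylates, and the same sequence is rehearsed on the monomer in step 7. Ring C closes in the 5-exo-tet mode. No stereocentre is created at C11, and C8 is inverted from S to R by backside attack, so the cis bromo mesylate gives the trans ring fusion while C7 is untouched. The step needs chemoselectivity for the alkenyl bromide over the enone, the dienone, the spiro-lactone and the secondary mesylate, and clean single inversion at C8. This is secured by the fast oxidative addition of the C(sp2)–Br bond, the absence of iodide or other halide additives that could pre-invert C8 or activate the mesylate, the large excess of CO2, and the geometry: with the mesylate axial and the C11 carboxylate equatorial on neighbouring carbons, only this carboxylate can reach the backside of C8 in a five-membered transition state.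

**Compound list**

1 | (E)-but-2-enal (crotonaldehyde) | C/C=C/C=O | starting material
2 | (triisopropylsilyl)acetylene | C#C[Si](C(C)C)(C(C)C)C(C)C | starting material
3 | (S)-3-methyl-5-(triisopropylsilyl)pent-4-ynal | O=CC[C@H](C)C#C[Si](C(C)C)(C(C)C)C(C)C | intermediate
4 | prop-2-yn-1-ol | C#CCO | starting material
5 | 3-bromoprop-1-ene (allyl bromide) | C=CCBr | starting material
6 | (Z)-2-bromohexa-2,5-dien-1-ol | OC/C(Br)=C/CC=C | intermediate
7 | (Z)-1,2-dibromohexa-2,5-diene | BrC/C(Br)=C/CC=C | intermediate
8 | trimethylsilyl ether of (3R,4R,6S)-2-bromo-6-methyl-3-(prop-2-en-1-yl)-8-(triisopropylsilyl)oct-1-en-7-yn-4-ol | CC(C)[Si](C(C)C)(C(C)C)C#C[C@@H](C)C[C@@H](O[Si](C)(C)C)[C@@H](CC=C)C(Br)=C | intermediate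
9 | (3R,4R,6S)-2-bromo-6-methyl-3-(prop-2-en-1-yl)oct-1-en-7-yn-4-ol (anti adduct) | C#C[C@@H](C)C[C@@H](O)[C@@H](CC=C)C(Br)=C | intermediate
10 | but-3-en-2-one (methyl vinyl ketone) | C=CC(C)=O | starting material
11 | (E)-4-[(4R,5R,7S)-4-(1-bromoethenyl)-5-hydroxy-7-methylcyclohept-1-en-1-yl]but-3-en-2-one (trans bromo alcohol) | O[C@@H]1C[C@H](C)C(/C=C/C(C)=O)=CC[C@H]1C(Br)=C | intermediate
12 | (1R,2R,6S)-2-(1-bromoethenyl)-6-methyl-5-[(E)-3-oxobut-1-en-1-yl]cyclohept-4-en-1-yl methanesulfonate (trans mesylate) | CS(=O)(=O)O[C@@H]1C[C@H](C)C(/C=C/C(C)=O)=CC[C@H]1C(Br)=C | intermediate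
13 | manganese carboxylate of 12 (CO2 in place of Br), drawn as the free acid 2-[(1S,5S,7R)-7-(methanesulfonyloxy)-5-methyl-4-[(E)-3-oxobut-1-en-1-yl]cyclohept-3-en-1-yl]prop-2-enoic acid | CS(=O)(=O)O[C@@H]1C[C@H](C)C(/C=C/C(C)=O)=CC[C@H]1C(=C)C(=O)O | intermediate
14 | (3aS,7S,8aS)-7-methyl-3-methylidene-6-[(E)-3-oxobut-1-en-1-yl]-4,7,8,8a-tetrahydro-3aH-cyclohepta[b]furan-2-one (cis-fused lactone) | C=C1C(=O)O[C@H]2C[C@H](C)C(/C=C/C(C)=O)=CC[C@@H]12 | intermediate
15 | (1S,2R,6S)-2-(1-bromoethenyl)-6-methyl-5-[(E)-3-oxobut-1-en-1-yl]cyclohept-4-en-1-yl methanesulfonate (cis mesylate) | CS(=O)(=O)O[C@H]1C[C@H](C)C(/C=C/C(C)=O)=CC[C@H]1C(Br)=C | intermediate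
16 | Diels–Alder adduct (ring B with C1=C2; 3-acetyl with H-3 cis to H-5; 7-(1-bromoethenyl) cis to 8-mesyloxy; spiro at C11' to the cis-lactone of fragment 2; 3S,5S,7R,8S,10S,7'S,8'S,10'S,11'R) | CS(=O)(=O)O[C@H]1C[C@H](C)C2=C[C@H](C(C)=O)[C@]3(C[C@@H]2C[C@H]1C(Br)=C)C(=O)O[C@H]4C[C@H](C)C(/C=C/C(C)=O)=CC[C@@H]34 | intermediate
17 | C1 hydroperoxide of 18 (OOH in place of OH; 1R) | CS(=O)(=O)O[C@H]1C[C@H](C)[C@]2(OO)C=C(C(C)=O)[C@]3(C[C@@H]2C[C@H]1C(Br)=C)C(=O)O[C@H]4C[C@H](C)C(/C=C/C(C)=O)=CC[C@@H]34 | intermediate
18 | C1 tertiary alcohol (C1–OH cis to H-5; ring B enone C2=C3–C4=O; 7-(1-bromoethenyl) cis to 8-mesyloxy; 1R,5S,7R,8S,10S,7'S,8'S,10'S,11'R) | CS(=O)(=O)O[C@H]1C[C@H](C)[C@]2(O)C=C(C(C)=O)[C@]3(C[C@@H]2C[C@H]1C(Br)=C)C(=O)O[C@H]4C[C@H](C)C(/C=C/C(C)=O)=CC[C@@H]34 | intermediate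
19 | C12 carboxylate of 18 (CO2 in place of Br at C11; manganese salt, drawn as the free acid) | CS(=O)(=O)O[C@H]1C[C@H](C)[C@]2(O)C=C(C(C)=O)[C@]3(C[C@@H]2C[C@H]1C(=C)C(=O)O)C(=O)O[C@H]4C[C@H](C)C(/C=C/C(C)=O)=CC[C@@H]34 | intermediate
20 | CNP0168949.5 (1R,5S,7S,8R,10S,7'S,8'S,10'S,11'R) | C=C1C(=O)O[C@@H]2C[C@H](C)[C@]3(O)C=C(C(C)=O)[C@]4(C[C@@H]3C[C@@H]12)C(=O)O[C@H]1C[C@H](C)C(/C=C/C(C)=O)=CC[C@H]14 | target

**Count.** Total steps: 11. Longest linear sequence: 9 steps (steps 2, 3, 4, 5, 6, 7, 9, 10, 11).

**Steps most likely to fail**

Step 11. Low-valent nickel and manganese may engage the enone, the dienone or the newly formed α-methylene lactone (reductive coupling, conjugate reduction), or the alkenylnickel may be protonated instead of carboxylated. The fallback avoids reductive conditions altogether: 18 is treated with Pd(OAc)2, 1,1'-bis(diphenylphosphino)ferrocene, CO (1 atm), Et3N and water in DMF at 60 °C. Oxidative addition and CO insertion give an acylpalladium that water hydrolyses to the triethylammonium form of carboxylate 19, which closes ring C by the same SN2 displacement. The carboxyl carbon then comes from CO and the ring oxygen from water. The fallback sets out from 18 and returns at 20; it makes no compound outside the list (entry F0). The same change would serve step 7, from 12 to 14 through the ammonium form of 13.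

Step 9. The two electron-poor partners may combine so slowly that the secondary mesylate is lost by elimination on prolonged heating, or 14 may add to itself. The fallback moves the inversion behind the cycloaddition, so that the diene carries no leaving group while it is heated. The trans bromo alcohol 11 (threefold excess) and 14 in toluene with BHT at 85 to 100 °C should give the Diels–Alder adduct with a free trans C8 hydroxyl F1, the facial bias then resting on the C7 bromovinyl group alone. MsOH, Et3N, PPh3 and DIAD in toluene, as in step 8, install the mesylate with inversion under neutral conditions that do not isomerise the β,γ-unsaturated ketone. The fallback sets out from 11 and returns at 16.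

Step 10. Singlet oxygen may abstract H-10 or H-5 instead of H-3, so that oxygen ends at C2, or it may attack the face of ring B that carries the acetyl group. The fallback separates oxygen delivery from the alkene shift. Dimethyldioxirane in acetone at −20 °C should epoxidise only the electron-rich C1=C2 alkene of 16 on the face of H-5 and give the 1,2-epoxide F2. DBU (0.2 equiv) in CH2Cl2 at 0 °C then removes the acidic H-3 and opens the epoxide by E1cB elimination, which leaves the oxygen on C1 and the alkene at C2=C3. The fallback sets out from 16 and returns at 18.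

**Further compounds**

F0 | step 11 | none | none
F1 | step 9 | Diels–Alder adduct with a free trans C8 hydroxyl (analogue of 16 with OH in place of OMs; 3S,5S,7R,8R,10S,7'S,8'S,10'S,11'R) | O[C@@H]1C[C@H](C)C2=C[C@H](C(C)=O)[C@]3(C[C@@H]2C[C@H]1C(Br)=C)C(=O)O[C@H]4C[C@H](C)C(/C=C/C(C)=O)=CC[C@@H]34
F2 | step 10 | 1,2-epoxide of 16 (epoxide oxygen cis to H-5) | CS(=O)(=O)O[C@H]1C[C@H](C)[C@]2(O6)[C@@H]6[C@H](C(C)=O)[C@]3(C[C@@H]2C[C@H]1C(Br)=C)C(=O)O[C@H]4C[C@H](C)C(/C=C/C(C)=O)=CC[C@@H]34
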